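**Strategy.** Opening the furan-2,4-dione ring at O1–C5 and C4–C5 reduces the target to its quaternary C3. This carbon carries two carboxyl carbons (future C2 and C4), an aryl group and a prenyl group. The key step exploits the fact that the C3 prenyl alkene can reach both carbonyl carbons, which are enantiotopic in the 2-aryl-2-prenylmalonic acid 8 (phenol silylated). Catalytic enantioselective iodolactonisation closes one carboxyl onto the alkene. This one operation sets C3, masks the C2 carboxyl as a temporary δ-lactone and leaves the C4 carboxyl free for chain extension. Zinc later returns the prenyl group and the acid. A 5-exo-dig closure at the carbinol oxidation level, oxidation and desilylation complete the ring.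

Key step: step 6

Assumption: the sense of induction on 8 cannot be predicted, so the catalyst antipode that gives (3S)-10 is used (both are accessible). C5 is drawn (R) for the chair with iodine and free carboxyl equatorial, and its C5 epimer with the same C3 configuration would serve equally.

Abbreviations: prenyl = 3-methylbut-2-en-1-yl; TIPS = triisopropylsilyl.

Step 1
Reactants: 1 4-iodophenol; 2 prenyl bromide
Product: 3 4-iodo-2-prenylphenol
Conditions: NaH (1.05 equiv), toluene, 0 °C; then 2 (1.0 equiv), rt
Reagents that add atoms: none
Why: Ortho-selective C-alkylation of a phenoxide, in which the tight sodium ion pair in non-polar toluene shields oxygen and directs SN2 attack on the primary carbon of 2 from the ortho carbon, the para position being blocked by iodine.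

Step 2
Reactants: 3 4-iodo-2-prenylphenol
Product: 4 (4-iodo-2-prenylphenoxy)triisopropylsilane
Conditions: TIPSCl, imidazole, DMF, rt
Reagents that add atoms: triisopropylsilyl chloride, CC(C)[Si](Cl)(C(C)C)C(C)C
Why: Imidazole-promoted silyl ether formation, giving a bulky aryl silyl ether that makes the phenol oxygen non-nucleophilic and should survive all later basic, organometallic and reductive steps, while 4 serves as the common source of both aryl groups.

Step 3
Reactants: 4 (4-iodo-2-prenylphenoxy)triisopropylsilane; 5 diallyl malonate
Product: 6 diallyl 2-[3-prenyl-4-(triisopropylsilyloxy)phenyl]malonate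
Conditions: CuI (10 mol %), 2-picolinic acid (20 mol %), Cs2CO3 (3 equiv), 1,4-dioxane, rt
Reagents that add atoms: none
Why: Copper-catalysed α-arylation of a malonate (Hurtley-type coupling), which runs at room temperature with aryl iodides including electron-rich ones and leaves allyl esters, the silyl ether and the trisubstituted alkene untouched.

Step 4
Reactants: 6 diallyl 2-[3-prenyl-4-(triisopropylsilyloxy)phenyl]malonate; 2 prenyl bromide
Product: 7 diallyl 2-prenyl-2-[3-prenyl-4-(triisopropylsilyloxy)phenyl]malonate
Conditions: NaH, THF, 0 °C; then 2, 0 °C to rt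
Reagents that add atoms: none
Why: Malonic ester alkylation, in which the stabilised aryl malonate enolate attacks the primary carbon of 2 by SN2 and builds the prochiral quaternary carbon.

Step 5
Reactants: 7 diallyl 2-prenyl-2-[3-prenyl-4-(triisopropylsilyloxy)phenyl]malonate
Product: 8 2-prenyl-2-[3-prenyl-4-(triisopropylsilyloxy)phenyl]malonic acid
Conditions: Pd(PPh3)4 (5 mol %), morpholine (4 equiv), THF, 0 °C to rt; cold aq KHSO4 work-up, no heating, used at once
Reagents that add atoms: none
Why: Tsuji–Trost deallylation, in which zerovalent palladium ionises both allyl esters and morpholine traps the π-allyl units, so the hindered esters leave under neutral conditions without the hot base that would threaten the aryl silyl ether or the heat that would decarboxylate the aryl malonic acid.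

Step 6
Reactants: 8 2-prenyl-2-[3-prenyl-4-(triisopropylsilyloxy)phenyl]malonic acid; 9 N-iodosuccinimide
Product: 10 (3S,5R)-5-iodo-6,6-dimethyl-2-oxo-3-[3-prenyl-4-(triisopropylsilyloxy)phenyl]tetrahydropyran-3-carboxylic acid
Conditions: chiral bis(amidine) from 1,2-diphenylethane-1,2-diamine and 2-chloro-4-(pyrrolidin-1-yl)quinoline as its 1:1 HNTf2 salt (10 mol %), 9 (1.05 equiv), toluene, −50 °C, dark
Reagents that add atoms: none
Why: The free amidine of the catalyst deprotonates one carboxyl group of 8 and holds the hydrogen malonate in a hydrogen-bonded chiral ion pair while the amidinium N–H activates 9, so that iodonium transfer to the C3 prenyl alkene and anti attack of the bound carboxylate oxygen on the tertiary alkene carbon take place inside the chiral pocket. The closest known reaction type is catalytic enantioselective iodolactonisation with NIS under bifunctional Brønsted base/acid catalysis, including its desymmetrising variants. The single ring formed, the δ-lactone, closes 6-endo-trig because the dimethyl-substituted carbon carries most of the positive charge of the iodonium ion; any 5-exo-trig γ-lactone with the same C3 configuration can be carried on, since zinc regenerates the same alkene from both. C3 is controlled by the catalyst, which decides which enantiotopic carboxyl group becomes the lactone carbonyl, and C5 by the chair-like transition state (iodine and free carboxyl equatorial) that ties the alkene face to that choice; C6 is not stereogenic, so the anti addition leaves no further record. The step needs selection between two carboxyl groups, between two prenyl alkenes and against the arene: only the C3 prenyl group has a carboxylate within reach, an iodonium ion on the aryl prenyl group finds no internal nucleophile (the phenol oxygen is buried under TIPS) and hands the iodine back, and the ring positions that could reach the C3 iodonium ion are meta to the silyloxy group. A diastereomer with inverted C3 is removed here by chromatography or crystallisation, because it would count as the wrong enantiomer once C5 is erased in step 11.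

Step 7
Reactants: 10 (3S,5R)-iodolactone carboxylic acid
Product: 12 (3S,5R)-5-iodo-6,6-dimethyl-2-oxo-3-[3-prenyl-4-(triisopropylsilyloxy)phenyl]tetrahydropyran-3-carbaldehyde, via acid chloride 11 (not isolated)
Conditions: 1-chloro-N,N,2-trimethylpropenylamine (1.1 equiv), CH2Cl2, 0 °C; then LiAlH(OtBu)3 (1.05 equiv), THF, −78 °C
Reagents that add atoms: none
Why: Neutral acid chloride formation followed by partial reduction of the acyl chloride with a bulky alkoxyaluminium hydride, which at −78 °C attacks an acyl chloride far faster than a lactone, an alkyl iodide or the hindered aldehyde formed, while C3 has no α-hydrogen and cannot epimerise.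

Step 8
Reactants: 4 (4-iodo-2-prenylphenoxy)triisopropylsilane; 13 ethynyltrimethylsilane
Product: 14 triisopropyl{2-prenyl-4-[(trimethylsilyl)ethynyl]phenoxy}silane
Conditions: PdCl2(PPh3)2 (2 mol %), CuI (4 mol %), Et3N, THF, rt
Reagents that add atoms: none
Why: Sonogashira coupling of an aryl iodide, which proceeds at room temperature and does not touch the trisubstituted alkene or the silyl ether.

Step 9
Reactants: 14 triisopropyl{2-prenyl-4-[(trimethylsilyl)ethynyl]phenoxy}silane
Product: 15 (4-ethynyl-2-prenylphenoxy)triisopropylsilane
Conditions: K2CO3 (0.2 equiv), MeOH/CH2Cl2, 0 °C to rt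
Reagents that add atoms: none
Why: Base-catalysed methanolysis of the alkynyl C–Si bond (protodesilylation), which is much faster than attack on the hindered aryl TIPS ether.

Step 10
Reactants: 12 (3S,5R)-iodolactone carbaldehyde; 15 (4-ethynyl-2-prenylphenoxy)triisopropylsilane
Product: 17 (3S,5R)-3-{1-hydroxy-3-[3-prenyl-4-(triisopropylsilyloxy)phenyl]prop-2-yn-1-yl}-5-iodo-6,6-dimethyl-3-[3-prenyl-4-(triisopropylsilyloxy)phenyl]tetrahydropyran-2-one (both carbinol epimers), via lithium acetylide 16 (not isolated)
Conditions: 15 (1.2 equiv), n-BuLi (1.15 equiv), THF, −78 °C; then 12, −78 °C; AcOH quench at −78 °C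
Reagents that add atoms: none
Why: 1,2-Addition of a lithium acetylide to an aldehyde, chemoselective at −78 °C over the hindered lactone, with a cold acidic quench to forestall retro-aldol cleavage; the new carbinol centre needs no control because it becomes the C4 ketone in step 13.

Step 11
Reactants: 17 iodolactone propargylic alcohol
Product: 18 (2S)-2-{1-hydroxy-3-[3-prenyl-4-(triisopropylsilyloxy)phenyl]prop-2-yn-1-yl}-5-methyl-2-[3-prenyl-4-(triisopropylsilyloxy)phenyl]hex-4-enoic acid (both carbinol epimers)
Conditions: Zn dust (activated), AcOH, THF, 0 °C to rt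
Reagents that add atoms: none
Why: Zinc-mediated reductive β-elimination of the vicinal iodo/acyloxy pair (the reverse of iodolactonisation), which expels the carboxylate, erases C5 and restores the prenyl alkene, while the aryl alkyne and the propargylic alcohol are inert to plain zinc and a β-hydroxy acid does not decarboxylate.

Step 12
Reactants: 18 β-hydroxy-γ,δ-alkynoic acid
Product: 19 (3S,5Z)-4-hydroxy-3-prenyl-3-[3-prenyl-4-(triisopropylsilyloxy)phenyl]-5-[3-prenyl-4-(triisopropylsilyloxy)benzylidene]dihydrofuran-2(3H)-one (both C4 epimers)
Conditions: Ag2CO3 (10 mol %), toluene, rt, dark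
Reagents that add atoms: none
Why: Silver-catalysed cycloisomerisation of a γ,δ-alkynoic acid, a 5-exo-dig closure helped by the propargylic C–O bond and the quaternary C3, in which anti attack of the carboxylate on the silver-bound alkyne and protodemetalation place aryl group and ring oxygen cis (Z); closing at the carbinol level avoids both an ynone, which would steer attack to the distal carbon (6-endo), and a β-keto acid, which would lose CO2.

Step 13
Reactants: 19 4-hydroxy-5-benzylidene lactone
Product: 20 (3S,5Z)-3-prenyl-3-[3-prenyl-4-(triisopropylsilyloxy)phenyl]-5-[3-prenyl-4-(triisopropylsilyloxy)benzylidene]furan-2,4(3H,5H)-dione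
Conditions: Dess–Martin periodinane (1.3 equiv), CH2Cl2, 0 °C to rt
Reagents that add atoms: none
Why: Dess–Martin oxidation of a hindered allylic secondary alcohol, which converges both C4 epimers on one ketone and is compatible with silyl-protected phenols, prenyl alkenes and the enol ester.

Step 14
Reactants: 20 bis(TIPS) ether of the target
Product: 21 (3S,5Z)-5-(4-hydroxy-3-prenylbenzylidene)-3-(4-hydroxy-3-prenylphenyl)-3-prenylfuran-2,4(3H,5H)-dione
Conditions: TBAF (2.4 equiv), AcOH (2.4 equiv), THF, 0 °C
Reagents that add atoms: none
Why: Fluoride-mediated cleavage of two aryl silyl ethers, buffered with acetic acid so that no free base can open the non-enolisable β-keto lactone and no strong acid can cyclise the ortho-prenylphenols, with C3 (quaternary) and the thermodynamically preferred Z alkene unaffected.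

**Compound list**

1 | 4-iodophenol | Oc1ccc(I)cc1 | starting material
2 | prenyl bromide (1-bromo-3-methylbut-2-ene) | CC(C)=CCBr | starting material
3 | 4-iodo-2-prenylphenol | CC(C)=CCc1cc(I)ccc1O | intermediate
4 | (4-iodo-2-prenylphenoxy)triisopropylsilane | CC(C)=CCc1cc(I)ccc1O[Si](C(C)C)(C(C)C)C(C)C | intermediate
5 | diallyl malonate | C=CCOC(=O)CC(=O)OCC=C | starting material
6 | diallyl 2-[3-prenyl-4-(triisopropylsilyloxy)phenyl]malonate | C=CCOC(=O)C(c1ccc(O[Si](C(C)C)(C(C)C)C(C)C)c(CC=C(C)C)c1)C(=O)OCC=C | intermediate
7 | diallyl 2-prenyl-2-[3-prenyl-4-(triisopropylsilyloxy)phenyl]malonate | C=CCOC(=O)C(CC=C(C)C)(c1ccc(O[Si](C(C)C)(C(C)C)C(C)C)c(CC=C(C)C)c1)C(=O)OCC=C | intermediate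
8 | 2-prenyl-2-[3-prenyl-4-(triisopropylsilyloxy)phenyl]malonic acid | OC(=O)C(CC=C(C)C)(c1ccc(O[Si](C(C)C)(C(C)C)C(C)C)c(CC=C(C)C)c1)C(O)=O | intermediate
9 | N-iodosuccinimide | O=C1CCC(=O)N1I | starting material
10 | (3S,5R)-5-iodo-6,6-dimethyl-2-oxo-3-[3-prenyl-4-(triisopropylsilyloxy)phenyl]tetrahydropyran-3-carboxylic acid | CC1(C)OC(=O)[C@@](C[C@H]1I)(c2ccc(O[Si](C(C)C)(C(C)C)C(C)C)c(CC=C(C)C)c2)C(O)=O | intermediate
11 | (3R,5R)-acid chloride of 10 (same spatial arrangement, descriptor changes by priority; not isolated) | CC1(C)OC(=O)[C@@](C[C@H]1I)(c2ccc(O[Si](C(C)C)(C(C)C)C(C)C)c(CC=C(C)C)c2)C(Cl)=O | intermediate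
12 | (3S,5R)-5-iodo-6,6-dimethyl-2-oxo-3-[3-prenyl-4-(triisopropylsilyloxy)phenyl]tetrahydropyran-3-carbaldehyde | CC1(C)OC(=O)[C@@](C[C@H]1I)(c2ccc(O[Si](C(C)C)(C(C)C)C(C)C)c(CC=C(C)C)c2)C=O | intermediate
13 | ethynyltrimethylsilane | C#C[Si](C)(C)C | starting material
14 | triisopropyl{2-prenyl-4-[(trimethylsilyl)ethynyl]phenoxy}silane | CC(C)=CCc1cc(C#C[Si](C)(C)C)ccc1O[Si](C(C)C)(C(C)C)C(C)C | intermediate
15 | (4-ethynyl-2-prenylphenoxy)triisopropylsilane | CC(C)=CCc1cc(C#C)ccc1O[Si](C(C)C)(C(C)C)C(C)C | intermediate
16 | lithium acetylide of 15 (not isolated) | [Li]C#Cc1ccc(O[Si](C(C)C)(C(C)C)C(C)C)c(CC=C(C)C)c1 | intermediate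
17 | (3S,5R)-iodolactone propargylic alcohol, carbinol centre unassigned (both epimers) | CC1(C)OC(=O)[C@@](C[C@H]1I)(c2ccc(O[Si](C(C)C)(C(C)C)C(C)C)c(CC=C(C)C)c2)C(O)C#Cc3ccc(O[Si](C(C)C)(C(C)C)C(C)C)c(CC=C(C)C)c3 | intermediate
18 | (2S)-2-aryl-2-(1-hydroxy-3-arylprop-2-yn-1-yl)-5-methylhex-4-enoic acid, both aryl groups 3-prenyl-4-(triisopropylsilyloxy)phenyl, carbinol centre unassigned | OC(=O)[C@@](CC=C(C)C)(c1ccc(O[Si](C(C)C)(C(C)C)C(C)C)c(CC=C(C)C)c1)C(O)C#Cc2ccc(O[Si](C(C)C)(C(C)C)C(C)C)c(CC=C(C)C)c2 | intermediate
19 | (3S,5Z)-4-hydroxy-5-benzylidene lactone, bis(TIPS) ether, C4 unassigned | CC(C)=CCc1cc(/C=C2\OC(=O)[C@@](CC=C(C)C)(c3ccc(O[Si](C(C)C)(C(C)C)C(C)C)c(CC=C(C)C)c3)C2O)ccc1O[Si](C(C)C)(C(C)C)C(C)C | intermediate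
20 | (3S,5Z)-furan-2,4-dione, bis(TIPS) ether of the target | CC(C)=CCc1cc(/C=C2\OC(=O)[C@@](CC=C(C)C)(c3ccc(O[Si](C(C)C)(C(C)C)C(C)C)c(CC=C(C)C)c3)C2=O)ccc1O[Si](C(C)C)(C(C)C)C(C)C | intermediate
21 | (3S,5Z)-5-(4-hydroxy-3-prenylbenzylidene)-3-(4-hydroxy-3-prenylphenyl)-3-prenylfuran-2,4(3H,5H)-dione (CNP0567773.1) | CC(C)=CCc1cc(/C=C2\OC(=O)[C@@](CC=C(C)C)(c3ccc(O)c(CC=C(C)C)c3)C2=O)ccc1O | target

**Step count.** Total steps: 14. Longest linear sequence: 12 (steps 1–7 and 10–14). Steps 8 and 9 branch from the common intermediate 4.

**Steps most likely to fail**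

1. Step 6. The enantiomeric purity at C3 could be lowered in three ways:
   - weak discrimination between the enantiotopic carboxyl groups;
   - an uncatalysed background closure;
   - leakage through the diastereomeric chair.

   The fallback is racemic closure followed by classical resolution. Setting out from 8, uncatalysed iodolactonisation with 9 in CH2Cl2 at 0 °C should give the racemic iodolactone acid F1. This is paired with one antipode of 1-phenylethylamine, whichever gives the less soluble salt of the 3S acid. Fractional crystallisation at or below room temperature should give the diastereomerically pure ammonium salt F2. Cold aqueous KHSO4 then releases 10, where the route is rejoined. The unwanted enantiomer in the mother liquor is not lost, because zinc in acetic acid returns it to achiral 8.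

2. Step 7. The activated aldehyde could be over-reduced, or the hindered acyl chloride could react incompletely, so the reduction does not stop cleanly at the aldehyde level. The fallback is a deliberate redox detour. Setting out from 10 through acid chloride 11, excess LiAlH(OtBu)3 (THF, −78 to 0 °C) should reduce the acyl group fully while sparing the lactone. This gives the (3S,5R)-hydroxymethyl lactone F3. Dess–Martin oxidation of this neopentyl-type alcohol comes back to the route at 12.

3. Step 10. Material could be lost through retro-aldol cleavage of the lithium alkoxide, attack of the acetylide on the lactone carbonyl, or base-induced loss of hydrogen iodide. The fallback forms the C4–C5 bond without a carbanion and adjusts the oxidation level afterwards. Setting out from 10 through acid chloride 11, acyl Sonogashira coupling with 15 (PdCl2(PPh3)2, CuI, Et3N, THF, rt) should give the (3S,5R)-iodolactone ynone F4. Luche reduction (NaBH4, CeCl3·7H2O, MeOH/THF, −78 °C) delivers the propargylic alcohol and rejoins the route at 17, bypassing 12.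

**Further compounds**

F1 | step 6 | racemic 5-iodo-6,6-dimethyl-2-oxo-3-[3-prenyl-4-(triisopropylsilyloxy)phenyl]tetrahydropyran-3-carboxylic acid (racemate of 10) | CC1(C)OC(=O)C(CC1I)(c2ccc(O[Si](C(C)C)(C(C)C)C(C)C)c(CC=C(C)C)c2)C(O)=O
F2 | step 6 | 1-phenylethylammonium salt of (3S,5R)-10 (amine stereocentre left unspecified in the SMILES) | CC1(C)OC(=O)[C@@](C[C@H]1I)(c2ccc(O[Si](C(C)C)(C(C)C)C(C)C)c(CC=C(C)C)c2)C(=O)[O-].CC([NH3+])c1ccccc1
F3 | step 7 | (3S,5R)-3-(hydroxymethyl)-5-iodo-6,6-dimethyl-3-[3-prenyl-4-(triisopropylsilyloxy)phenyl]tetrahydropyran-2-one | CC1(C)OC(=O)[C@@](C[C@H]1I)(c2ccc(O[Si](C(C)C)(C(C)C)C(C)C)c(CC=C(C)C)c2)CO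
F4 | step 10 | (3S,5R)-5-iodo-6,6-dimethyl-3-[3-prenyl-4-(triisopropylsilyloxy)phenyl]-3-{3-[3-prenyl-4-(triisopropylsilyloxy)phenyl]prop-2-ynoyl}tetrahydropyran-2-one | CC1(C)OC(=O)[C@@](C[C@H]1I)(c2ccc(O[Si](C(C)C)(C(C)C)C(C)C)c(CC=C(C)C)c2)C(=O)C#Cc3ccc(O[Si](C(C)C)(C(C)C)C(C)C)c(CC=C(C)C)c3
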